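**Plan**

- Feature used: ring B (C13, C14, C16, C17, C18, C19, C20) is a cyclohept-4-enone whose C14 ketone is γ,δ-unsaturated toward C18=C19. This is a Claisen retron that leads back to a ring-A-fused 2-methylene-5-(butenolid-3-yl)tetrahydrofuran.
- Cuts, in retrosynthetic order: C16–C26 (aldol, ring C); C16–C17 with O–C19 re-formed (retro-Claisen, ring B); O–C14 (alkynol cyclisation); C18–C19 (lactone-enolate aldol); C4–C5 and C13–C20 (Diels–Alder, ring A).
- Forward: ring A by Diels–Alder; the ring-D lactone is joined by aldol and unveiled as a butenolide; the tetrahydrofuran closes by gold-catalysed 5-exo cyclisation; ring B by Claisen ring expansion; ring C by aldol.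
- Stereochemistry: C4, C13 and C20 come from one catalyst-controlled endo Diels–Alder; C24 from the (S)-lactone tosylate (L-glutamic acid pool); C19 from Felkin–Anh addition; C17 is relayed from C19 through the chair Claisen array; C16 and C26 come from the cis-fused, reversible aldol.

Key step: step 13

Remarks: atom labels follow the order of atoms in the target SMILES (ring A: C4, C5, C6, C8, C13, C20; ring C: C16, C17, C24, C25, C26; ring D: C17, C18, C21, O23, C24). Assumed: compounds 2, 6 and 10, LDA solution and both enantiomers of the imidazolidinone catalyst are bought. The β-keto ester is carried and drawn as its enol, as in the target.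

**Route**

Step 1
Reactants: 1 methyl acetoacetate; 2 3-(trimethylsilyl)prop-2-ynal
Product: 3 methyl (2Z)-2-acetyl-5-(trimethylsilyl)pent-2-en-4-ynoate
Conditions: TiCl4 (2 equiv), pyridine (4 equiv), THF, 0 °C → rt; chromatography
Reagents that add atoms: none
Why: Knoevenagel condensation under TiCl4/pyridine, which activates the ynal without a nucleophilic amine that would add to the triple bond; the Z isomer (alkynyl cis to the ester, trans to the coplanar acetyl group) is expected to predominate and is separated from any E isomer, which can be re-equilibrated.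

Step 2
Reactants: 3 methyl (2Z)-2-acetyl-5-(trimethylsilyl)pent-2-en-4-ynoate
Product: 4 methyl (2Z)-2-{1-[(tert-butyldimethylsilyl)oxy]ethenyl}-5-(trimethylsilyl)pent-2-en-4-ynoate
Conditions: TBSOTf (1.2 equiv), Et3N (1.5 equiv), CH2Cl2, −78 → 0 °C
Reagents that add atoms: tert-butyldimethylsilyl trifluoromethanesulfonate, CC(C)(C)[Si](C)(C)OS(=O)(=O)C(F)(F)F
Why: Soft enolisation and O-silylation of the methyl ketone (the only enolisable position) gives the cross-conjugated 2-silyloxy-1,3-diene without touching the C=C geometry, so the alkynyl group sits on the outside of the s-cis diene.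

Step 3
Reactants: 5 methacrolein; 6 (triphenylphosphoranylidene)acetaldehyde
Product: 7 (2E)-4-methylpenta-2,4-dienal
Conditions: 5 (3 equiv), toluene, rt → 40 °C; careful distillation
Reagents that add atoms: none
Why: Wittig olefination with a stabilised formyl ylide gives the E enal, and the excess of volatile methacrolein limits a second homologation.

Step 4
Reactants: 4 silyloxydiene (1.5 equiv); 7 (2E)-4-methylpenta-2,4-dienal
Product: 8 methyl (4R,5S,6S)-2-[(tert-butyldimethylsilyl)oxy]-5-formyl-4-(prop-1-en-2-yl)-6-[(trimethylsilyl)ethynyl]cyclohex-1-ene-1-carboxylate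
Conditions: (5R)-5-benzyl-2,2,3-trimethylimidazolidin-4-one·HCl (20 mol %), MeCN–H2O (95:5), −20 °C
Reagents that add atoms: none
Why: Iminium-catalysed endo Diels–Alder reaction: the CH2 terminus of the 2-silyloxydiene bonds to the β-carbon (C4) and C13 to the α-carbon (C20), the E dienophile fixes isopropenyl trans to formyl, the endo array with the outside alkynyl group fixes C13 cis to C20, and the benzyl group of the (5R)-catalyst shields one face of the E-iminium ion so that the diene adds to the Cα-Re/Cβ-Re face, giving 4R,20S (target labels).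

Step 5
Reactants: 8 trimethylsilyl-alkyne aldehyde
Product: 9 methyl (4R,5S,6R)-2-[(tert-butyldimethylsilyl)oxy]-6-ethynyl-5-formyl-4-(prop-1-en-2-yl)cyclohex-1-ene-1-carboxylate
Conditions: AgNO3 (10 mol %), acetone–H2O–CH2Cl2, rt
Reagents that add atoms: none
Why: Silver-catalysed protodesilylation cleaves only the C(sp)–Si bond under neutral conditions, leaving the O-silyl enol ether, the ester and the epimerisable aldehyde centre untouched; no stereocentre is formed (the descriptor at C6 changes only through CIP priority).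

Step 6
Reactants: 10 [(2S)-5-oxooxolan-2-yl]methyl 4-methylbenzenesulfonate
Product: 11 (5S)-5-(2-methylprop-2-en-1-yl)oxolan-2-one
Conditions: CuI (2 equiv), isopropenylmagnesium bromide (4 equiv), THF, −40 °C; then 10, −40 → −20 °C; aq NH4Cl
Reagents that add atoms: isopropenylmagnesium bromide, CC(=C)[Mg]Br
Why: SN2 displacement of the primary tosylate by a homocuprate, which at low temperature is faster than attack on the lactone carbonyl; the stereocentre is not involved.

Step 7
Reactants: 11 (5S)-5-(2-methylprop-2-en-1-yl)oxolan-2-one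
Product: 13 (5S)-5-(2-oxopropyl)oxolan-2-one, via ozonide 12 (not isolated)
Conditions: O3, CH2Cl2, −78 °C; then PPh3, −78 °C → rt
Reagents that add atoms: ozone, [O-][O+]=O
Why: Ozonolysis (Criegee mechanism) of the only C=C bond, the ozonide being reduced by triphenylphosphine to the methyl ketone.

Step 8
Reactants: 13 (5S)-5-(2-oxopropyl)oxolan-2-one
Product: 14 (5S)-5-[(2-methyl-1,3-dioxolan-2-yl)methyl]oxolan-2-one
Conditions: 1,2-bis(trimethylsilyloxy)ethane (1.5 equiv), TMSOTf (5 mol %), CH2Cl2, −78 → −20 °C
Reagents that add atoms: 1,2-bis(trimethylsilyloxy)ethane, C[Si](C)(C)OCCO[Si](C)(C)C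
Why: Aprotic silyl-triflate-catalysed ketalisation with the bis-silyl ether of ethylene glycol protects the methyl ketone for the two enolate steps without opening the lactone.

Step 9
Reactants: 14 ketal lactone
Product: 16 (3RS,5R)-5-[(2-methyl-1,3-dioxolan-2-yl)methyl]-3-(phenylselanyl)oxolan-2-one, via lithium enolate 15 (not isolated)
Conditions: LDA (1.1 equiv), THF, −78 °C; then PhSeCl (1.15 equiv), −78 °C
Reagents that add atoms: benzeneselenenyl chloride, Cl[Se]c1ccccc1
Why: α-Selenenylation of the lactone lithium enolate; both C3 epimers are usable because this centre becomes sp2 later, and C5 is untouched (its descriptor changes only through CIP priority).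

Step 10
Reactants: 16 α-seleno lactone; 9 ring-A aldehyde
Product: 18 methyl (4R,5S,6R)-2-[(tert-butyldimethylsilyl)oxy]-6-ethynyl-5-[(S)-hydroxy{(3RS,5R)-5-[(2-methyl-1,3-dioxolan-2-yl)methyl]-2-oxo-3-(phenylselanyl)oxolan-3-yl}methyl]-4-(prop-1-en-2-yl)cyclohex-1-ene-1-carboxylate, via lithium enolate 17 (not isolated)
Conditions: LDA (1.05 equiv), THF, −78 °C; then 9, −78 °C; AcOH quench at −78 °C
Reagents that add atoms: none
Why: Aldol addition of the α-seleno lactone enolate to the aldehyde: with the formyl group equatorial between the equatorial isopropenyl group on C4 and the axial ethynyl group on C13, the enolate approaches anti to the C20–C4 bond and past H20 (Felkin–Anh, C4 as the large group), which should set 19S; the selenium-bearing centre forms as a mixture that is erased in the next step.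

Step 11
Reactants: 18 β-hydroxy selenide
Product: 20 methyl (4R,5S,6R)-2-[(tert-butyldimethylsilyl)oxy]-6-ethynyl-5-[(S)-hydroxy{(5R)-5-[(2-methyl-1,3-dioxolan-2-yl)methyl]-2-oxo-2,5-dihydrofuran-3-yl}methyl]-4-(prop-1-en-2-yl)cyclohex-1-ene-1-carboxylate, via selenoxide 19 (not isolated)
Conditions: NaIO4 (2 equiv), NaHCO3, THF–MeOH–H2O, 0 °C → rt
Reagents that add atoms: none
Why: Selenide oxidation and syn selenoxide elimination, which runs toward the ring CH2 (C17) and not toward the carbinol C–H, so the α-(hydroxyalkyl)butenolide results; periodate leaves the alkenes, the alkyne and the silyl enol ether alone.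

Step 12
Reactants: 20 butenolide alkynol
Product: 21 methyl (1S,3aS,7R,7aS)-5-[(tert-butyldimethylsilyl)oxy]-3-methylidene-1-{(5R)-5-[(2-methyl-1,3-dioxolan-2-yl)methyl]-2-oxo-2,5-dihydrofuran-3-yl}-7-(prop-1-en-2-yl)-1,3,3a,6,7,7a-hexahydro-2-benzofuran-4-carboxylate
Conditions: AuCl (5 mol %), K2CO3 (10 mol %), MeCN, rt; filtration through Et3N-deactivated silica, used at once
Reagents that add atoms: none
Why: Gold(I)-catalysed 5-exo-dig hydroalkoxylation of the 4-pentyn-1-ol unit (anti oxyauration, protodeauration): the axial ethynyl group and the equatorial carbinol are cis, so the tetrahydrofuran closes cis-fused without a new stereocentre, and the small amount of carbonate keeps the medium free of acid that would move the exocyclic double bond.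

Step 13
Reactants: 21 ring-A-fused 2-methylene-5-(butenolid-3-yl)tetrahydrofuran
Product: 22 tricyclic keto lactone (rings A, B, D; 4R,13S,17R,20S,24R): ring-A TBS enol ether, C14 ketone, C18=C19 α-alkylidene γ-lactone, (2-methyl-1,3-dioxolan-2-yl)methyl on C24
Conditions: toluene (0.02 M), 2,6-di-tert-butyl-4-methylpyridine (0.2 equiv), base-washed sealed tube, 150 °C
Reagents that add atoms: none
Why: Heating triggers a concerted [3,3]-sigmatropic (Claisen) shift of the allyl vinyl ether C16=C14–O–C19–C18=C17: O–C19 breaks as C16–C17 forms, the enol ether becomes the C14 ketone and the butenolide double bond moves to C18=C19, so ester conjugation is kept. The closest known reactions are the ring expansion of 2-methylene-5-vinyltetrahydrofurans to cyclohept-4-enones and the Claisen rearrangement of ethers of Morita–Baylis–Hillman-type allylic alcohols. Ring B closes by ring expansion (five- to seven-membered): the C13–C20 bridge spans C14 and C19 of a chair-like six-atom array (an 8-oxabicyclo[3.2.1]octene-like transition state), which can deliver only the cis ring olefin. C17 is the only new stereocentre and is controlled by C19: the shift is suprafacial on the butenolide face that carries the C19–O bond, the butenolide lies on the convex face of the cis-fused bicycle (cis to H13 and H20), C24 is the equatorial (E) substituent and H17 the axial one, so H17 ends syn to H13 and H20 (17R) and the new bond is syn to C25. The step needs chair over boat selectivity (the boat would give the C17 epimer) and an intact exocyclic enol ether; the chair is the normal, less strained array and turns only H17 toward the endo hydrogens, while the hindered pyridine base, base-washed glass and the silylated ring-A enol keep acid away.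

Step 14
Reactants: 22 tricyclic keto lactone
Product: 23 seco-diketone (4R,13S,17R,20S,24R): free ring-A enol β-keto ester, C14 ketone, 2-oxopropyl group on C24
Conditions: 1 M aq HCl–THF (1:5), 0 °C → rt
Reagents that add atoms: water, O
Why: Aqueous acid hydrolyses the dioxolane (through the oxocarbenium ion) and the silyl enol ether (C-protonation, Si–O cleavage), the β-keto ester returning as its hydrogen-bonded enol with no stereocentre touched.

Step 15
Reactants: 23 seco-diketone
Product: 24 target CNP0268969.1 (4R,13S,16R,17R,20S,24R,26S)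
Conditions: DBU (1.2 equiv), CH2Cl2, −20 → 0 °C; pH 5 buffer
Reagents that add atoms: none
Why: Reversible intramolecular aldol addition (5-exo-trig) of the C14 ketone enolate at C16 onto the C26 ketone: a cyclopentane fused across C16–C17 and tethered through C24 can only form cis (16R), the C26 oxygen points toward the C14 carbonyl in a closed hydrogen-bonded array so that OH is cis to C14 and the methyl group convex (26S), the alternative C25-to-C14 closure would give a strained bridged ring and reverts, and the cis A/B fusion at C13 is the arrangement favoured by allylic strain with the C8 ester.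

**Compound list**

1 | methyl acetoacetate | CC(=O)CC(=O)OC | starting material
2 | 3-(trimethylsilyl)prop-2-ynal | C[Si](C)(C)C#CC=O | starting material
3 | methyl (2Z)-2-acetyl-5-(trimethylsilyl)pent-2-en-4-ynoate | CC(=O)/C(C(=O)OC)=C/C#C[Si](C)(C)C | intermediate
4 | methyl (2Z)-2-{1-[(tert-butyldimethylsilyl)oxy]ethenyl}-5-(trimethylsilyl)pent-2-en-4-ynoate | C=C(O[Si](C)(C)C(C)(C)C)/C(C(=O)OC)=C/C#C[Si](C)(C)C | intermediate
5 | methacrolein | CC(=C)C=O | starting material
6 | (triphenylphosphoranylidene)acetaldehyde | O=CC=P(c1ccccc1)(c1ccccc1)c1ccccc1 | starting material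
7 | (2E)-4-methylpenta-2,4-dienal | CC(=C)/C=C/C=O | intermediate
8 | methyl (4R,5S,6S)-2-[(tert-butyldimethylsilyl)oxy]-5-formyl-4-(prop-1-en-2-yl)-6-[(trimethylsilyl)ethynyl]cyclohex-1-ene-1-carboxylate | C=C(C)[C@@H]1CC(O[Si](C)(C)C(C)(C)C)=C(C(=O)OC)[C@@H](C#C[Si](C)(C)C)[C@H]1C=O | intermediate
9 | methyl (4R,5S,6R)-2-[(tert-butyldimethylsilyl)oxy]-6-ethynyl-5-formyl-4-(prop-1-en-2-yl)cyclohex-1-ene-1-carboxylate | C=C(C)[C@@H]1CC(O[Si](C)(C)C(C)(C)C)=C(C(=O)OC)[C@@H](C#C)[C@H]1C=O | intermediate
10 | [(2S)-5-oxooxolan-2-yl]methyl 4-methylbenzenesulfonate | Cc1ccc(cc1)S(=O)(=O)OC[C@@H]1CCC(=O)O1 | starting material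
11 | (5S)-5-(2-methylprop-2-en-1-yl)oxolan-2-one | C=C(C)C[C@@H]1CCC(=O)O1 | intermediate
12 | (5S)-5-[(3-methyl-1,2,4-trioxolan-3-yl)methyl]oxolan-2-one (ozonide, epimers at the trioxolane carbon) | CC1(C[C@@H]2CCC(=O)O2)OCOO1 | intermediate
13 | (5S)-5-(2-oxopropyl)oxolan-2-one | CC(=O)C[C@@H]1CCC(=O)O1 | intermediate
14 | (5S)-5-[(2-methyl-1,3-dioxolan-2-yl)methyl]oxolan-2-one | CC1(C[C@@H]2CCC(=O)O2)OCCO1 | intermediate
15 | lithium (5S)-5-[(2-methyl-1,3-dioxolan-2-yl)methyl]-4,5-dihydrofuran-2-olate | CC1(C[C@@H]2CC=C([O-])O2)OCCO1.[Li+] | intermediate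
16 | (3RS,5R)-5-[(2-methyl-1,3-dioxolan-2-yl)methyl]-3-(phenylselanyl)oxolan-2-one | CC1(C[C@@H]2CC([Se]c3ccccc3)C(=O)O2)OCCO1 | intermediate
17 | lithium (5R)-5-[(2-methyl-1,3-dioxolan-2-yl)methyl]-3-(phenylselanyl)-4,5-dihydrofuran-2-olate | CC1(C[C@@H]2CC([Se]c3ccccc3)=C([O-])O2)OCCO1.[Li+] | intermediate
18 | aldol adduct, methyl (4R,5S,6R)-2-[(tert-butyldimethylsilyl)oxy]-6-ethynyl-5-[(S)-hydroxy{(3RS,5R)-5-[(2-methyl-1,3-dioxolan-2-yl)methyl]-2-oxo-3-(phenylselanyl)oxolan-3-yl}methyl]-4-(prop-1-en-2-yl)cyclohex-1-ene-1-carboxylate | C=C(C)[C@@H]1CC(O[Si](C)(C)C(C)(C)C)=C(C(=O)OC)[C@@H](C#C)[C@H]1[C@H](O)C2([Se]c3ccccc3)C[C@@H](CC4(C)OCCO4)OC2=O | intermediate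
19 | selenoxide of 18 (3-phenylseleninyl lactone) | C=C(C)[C@@H]1CC(O[Si](C)(C)C(C)(C)C)=C(C(=O)OC)[C@@H](C#C)[C@H]1[C@H](O)C2([Se](=O)c3ccccc3)C[C@@H](CC4(C)OCCO4)OC2=O | intermediate
20 | methyl (4R,5S,6R)-2-[(tert-butyldimethylsilyl)oxy]-6-ethynyl-5-[(S)-hydroxy{(5R)-5-[(2-methyl-1,3-dioxolan-2-yl)methyl]-2-oxo-2,5-dihydrofuran-3-yl}methyl]-4-(prop-1-en-2-yl)cyclohex-1-ene-1-carboxylate | C=C(C)[C@@H]1CC(O[Si](C)(C)C(C)(C)C)=C(C(=O)OC)[C@@H](C#C)[C@H]1[C@H](O)C2=C[C@@H](CC3(C)OCCO3)OC2=O | intermediate
21 | methyl (1S,3aS,7R,7aS)-5-[(tert-butyldimethylsilyl)oxy]-3-methylidene-1-{(5R)-5-[(2-methyl-1,3-dioxolan-2-yl)methyl]-2-oxo-2,5-dihydrofuran-3-yl}-7-(prop-1-en-2-yl)-1,3,3a,6,7,7a-hexahydro-2-benzofuran-4-carboxylate | C=C(C)[C@@H]1CC(O[Si](C)(C)C(C)(C)C)=C(C(=O)OC)[C@H]2C(=C)O[C@H](C3=C[C@@H](CC4(C)OCCO4)OC3=O)[C@H]21 | intermediate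
22 | tricyclic keto lactone (rings A, B, D; 4R,13S,17R,20S,24R): TBS enol ether at C6, methyl ester on C8, C14 ketone, C18=C19 alkylidene lactone, (2-methyl-1,3-dioxolan-2-yl)methyl on C24 | C=C(C)[C@@H]1CC(O[Si](C)(C)C(C)(C)C)=C(C(=O)OC)[C@H]2C(=O)C[C@@H]3C(=C[C@H]21)C(=O)O[C@@H]3CC4(C)OCCO4 | intermediate
23 | seco-diketone (4R,13S,17R,20S,24R): enol β-keto ester, C14 ketone, 2-oxopropyl on C24 | C=C(C)[C@@H]1CC(O)=C(C(=O)OC)[C@H]2C(=O)C[C@@H]3C(=C[C@H]21)C(=O)O[C@@H]3CC(C)=O | intermediate
24 | CNP0268969.1 (4R,13S,16R,17R,20S,24R,26S) | C=C(C)[C@@H]1CC(O)=C(C(=O)OC)[C@H]2C(=O)[C@@H]3[C@@H]4C(=C[C@H]21)C(=O)O[C@@H]4C[C@]3(C)O | target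

**Step count and risks**

Total: 15 steps. Longest linear sequence: 10 steps (1, 2, 4, 5, 10–15; the lactone branch 6–9 then 10–15 is equally long).

Steps most likely to fail:

1. Step 13 (Claisen ring expansion). The rearrangement may leak through the boat-like array, in which C16 approaches anti to the C25 methylene, and so lose selectivity at C17. Traces of acid may also move the exocyclic double bond into conjugation with the ring-A enoate before the shift occurs. Fallback, setting out from 20 and returning at 22: 20 is equilibrated at C24 through its 2-hydroxyfuran tautomer (DBU cat., CH2Cl2) and the C24-epimeric butenolide alkynol F1 is separated while 20 is recycled. The same gold cyclisation gives the epimeric enol ether F2. Its chair rearrangement now forms C16–C17 anti to the side chain and should give the 24-epi keto lactone F3. The lactone is opened (LiOH, THF–H2O, 0 °C) to the hydroxy acid F4, and Mitsunobu lactonisation (PPh3, DIAD, THF) closes ring D with inversion at C24 to give 22.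

2. Step 4 (Diels–Alder). The silyl enol ether of the diene may hydrolyse under the aqueous iminium conditions, or the reaction may go stepwise (Mukaiyama–Michael, then ring closure) and erode the endo selectivity that sets C13. Fallback, setting out from 7 (with 4) and returning at 8: Pinnick oxidation of 7 gives (2E)-4-methylpenta-2,4-dienoic acid F5. Its mixed pivalic anhydride acylates lithiated (4R)-4-benzyl-1,3-oxazolidin-2-one to the imide F6. The Et2AlCl-promoted Diels–Alder reaction of the chelated s-cis imide with 4 (CH2Cl2, −78 °C, diene anti to the benzyl group) gives the cycloadduct F7 under anhydrous conditions. LiBH4 removes the auxiliary to give the primary alcohol F8, and Dess–Martin oxidation gives 8.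

3. Step 10 (aldol union). Addition of the fully substituted, selenium-bearing enolate to the hindered α-branched aldehyde may be slow and reversible, and Felkin selectivity at C19 may erode. Fallback, setting out from 16 (with 9) and returning at 20: 16 is oxidised (NaIO4) to its selenoxide F9, which eliminates to the butenolide F10. Lithium benzeneselenolate (from diphenyl diselenide and n-BuLi, THF, −60 °C) adds to C17 anti to the side chain, and the secondary, less hindered lactone enolate so formed adds to 9 to give the β-seleno aldol F11. Periodate oxidation gives the selenoxide F12, which eliminates across C17–C18 to 20.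

**Further compounds**

F1 | step 13 | C24 epimer of 20 (5S-butenolide) | C=C(C)[C@@H]1CC(O[Si](C)(C)C(C)(C)C)=C(C(=O)OC)[C@@H](C#C)[C@H]1[C@H](O)C2=C[C@H](CC3(C)OCCO3)OC2=O
F2 | step 13 | C24 epimer of 21 | C=C(C)[C@@H]1CC(O[Si](C)(C)C(C)(C)C)=C(C(=O)OC)[C@H]2C(=C)O[C@H](C3=C[C@H](CC4(C)OCCO4)OC3=O)[C@H]21
F3 | step 13 | C24 epimer of 22 | C=C(C)[C@@H]1CC(O[Si](C)(C)C(C)(C)C)=C(C(=O)OC)[C@H]2C(=O)C[C@@H]3C(=C[C@H]21)C(=O)O[C@H]3CC4(C)OCCO4
F4 | step 13 | hydroxy acid from F3 (C21 carboxylic acid, C24 secondary alcohol) | C=C(C)[C@@H]1CC(O[Si](C)(C)C(C)(C)C)=C(C(=O)OC)[C@H]2C(=O)C[C@@H]([C@@H](O)CC3(C)OCCO3)C(=C[C@H]21)C(=O)O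
F5 | step 4 | (2E)-4-methylpenta-2,4-dienoic acid | CC(=C)/C=C/C(=O)O
F6 | step 4 | (4R)-4-benzyl-3-[(2E)-4-methylpenta-2,4-dienoyl]-1,3-oxazolidin-2-one | CC(=C)/C=C/C(=O)N1[C@H](Cc2ccccc2)COC1=O
F7 | step 4 | Diels–Alder adduct carrying the N-acyl oxazolidinone on C20 in place of the formyl group of 8 | C=C(C)[C@@H]1CC(O[Si](C)(C)C(C)(C)C)=C(C(=O)OC)[C@@H](C#C[Si](C)(C)C)[C@H]1C(=O)N2[C@H](Cc3ccccc3)COC2=O
F8 | step 4 | primary alcohol corresponding to 8 (hydroxymethyl on C20) | C=C(C)[C@@H]1CC(O[Si](C)(C)C(C)(C)C)=C(C(=O)OC)[C@@H](C#C[Si](C)(C)C)[C@H]1CO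
F9 | step 10 | selenoxide of 16 | CC1(C[C@@H]2CC([Se](=O)c3ccccc3)C(=O)O2)OCCO1
F10 | step 10 | (5R)-5-[(2-methyl-1,3-dioxolan-2-yl)methyl]furan-2(5H)-one | CC1(C[C@@H]2C=CC(=O)O2)OCCO1
F11 | step 10 | β-seleno aldol (phenylselanyl on C17, hydrogen on C18, 19S carbinol) | C=C(C)[C@@H]1CC(O[Si](C)(C)C(C)(C)C)=C(C(=O)OC)[C@@H](C#C)[C@H]1[C@H](O)C2C([Se]c3ccccc3)[C@@H](CC4(C)OCCO4)OC2=O
F12 | step 10 | selenoxide of F11 | C=C(C)[C@@H]1CC(O[Si](C)(C)C(C)(C)C)=C(C(=O)OC)[C@@H](C#C)[C@H]1[C@H](O)C2C([Se](=O)c3ccccc3)[C@@H](CC4(C)OCCO4)OC2=O
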